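**Plan**

- Retrosynthesis starts in ring A: the 5,7-dihydroxy arene is taken back to a 7-hydroxy-5-oxo tetrahydro ring (dihydrophloroglucinol level), which returns to the phenol by one alcohol oxidation and tautomerisation.
- At that level O1–C2–C3–C4(=O)–C4a=C8a is a 2,3-dihydro-4H-pyran-4-one, a vinylogous ester whose β-carbon C8a is electrophilic. C2–C3 (aldol) and O1–C8a (addition–elimination) are therefore cut together: C2 and O1 come from 4-methoxy-3-prenylbenzaldehyde, and C3, C4 and ring A come from a 2-(1-silyloxyvinyl)-3-methoxycyclohexenone.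
- Forward: the ring A cyclohexenone is made from phloroglucinol in five steps and the aldehyde by one Stille prenylation. Ring C is then closed by catalytic asymmetric aldol addition and ring closure, and ring A is aromatised last by desilylation and oxidation.
- Stereochemistry: the only stereocentre, C2 (S), is set by the (S)-BINOL/Ti(OiPr)4 catalyst when C2–C3 forms. It is kept by using only non-basic, weakly acidic conditions afterwards.

Key step: step 7

Remark: the ring A carbinol carbon (C5 of the cyclohexenones, C7 of the chromenediones) is formed racemic and becomes sp2 in step 9. It is carried as both configurations and has no descriptor in names or SMILES.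

**Step 1**
Reactants: 1 phloroglucinol
Product: 2 5-hydroxycyclohexane-1,3-dione
Conditions: H2 (3 atm), Rh/Al2O3 (5 wt %), NaOH (1.0 equiv), H2O, rt; then HCl to pH 3, 0 °C
Reagents that add atoms: none
Why: Partial catalytic hydrogenation of the phenolate, the reaction type that turns resorcinol into cyclohexane-1,3-dione, should stop at the vinylogous carboxylate, and cold acidification avoids acid-catalysed dehydration to resorcinol.

**Step 2**
Reactants: 2 5-hydroxycyclohexane-1,3-dione
Product: 4 5-(tert-butyldimethylsilyloxy)cyclohexane-1,3-dione, via bis-silyl enone 3 (not isolated)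
Conditions: TBSCl (2.3 equiv), imidazole, DMF, rt; then 10% aq. citric acid, THF, rt
Reagents that add atoms: tert-butyldimethylsilyl chloride, CC(C)(C)[Si](C)(C)Cl
Why: Silyl ether formation with a silyl chloride and imidazole silylates both the alcohol and the enol (3, racemic), and the vinylogous silyl ester, far more labile than the secondary silyl ether, is hydrolysed by dilute acid to the symmetrical dione 4.

**Step 3**
Reactants: 4 5-(tert-butyldimethylsilyloxy)cyclohexane-1,3-dione
Product: 6 2-acetyl-5-(tert-butyldimethylsilyloxy)-3-hydroxycyclohex-2-en-1-one, via enol acetate 5 (not isolated)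
Conditions: AcOH, DCC, DMAP (0.3 equiv), Et3N, CH2Cl2, 0 °C to rt
Reagents that add atoms: acetic acid, CC(=O)O
Why: Steglich-type O-acylation of the enol followed by DMAP-mediated O-to-C acyl migration (Fries-type rearrangement of the enol ester) is the standard entry to 2-acylcyclohexane-1,3-diones, and the product sits as its ammonium enolate, in which the ring CH2 groups are not acidic, so the β-silyloxy group is not eliminated.

**Step 4**
Reactants: 6 2-acetyl-5-(tert-butyldimethylsilyloxy)-3-hydroxycyclohex-2-en-1-one
Product: 7 2-acetyl-5-(tert-butyldimethylsilyloxy)-3-methoxycyclohex-2-en-1-one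
Conditions: TMSCHN2 (1.3 equiv), MeOH/PhMe (1:4), 0 °C
Reagents that add atoms: trimethylsilyldiazomethane, C[Si](C)(C)C=[N+]=[N-]
Why: Diazoalkane O-methylation of an acidic enol: the β-triketone protonates the reagent and the ring enolate oxygen is methylated under neutral conditions to the endocyclic vinylogous methyl ester, as known for 2-acylcyclohexane-1,3-diones and diazomethane, and because methylation removes the symmetry of the ring 7 is racemic at C5.

**Step 5**
Reactants: 7 2-acetyl-5-(tert-butyldimethylsilyloxy)-3-methoxycyclohex-2-en-1-one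
Product: 8 5-(tert-butyldimethylsilyloxy)-3-methoxy-2-[1-(trimethylsilyloxy)vinyl]cyclohex-2-en-1-one
Conditions: TMSCl (3 equiv), LiN(SiMe3)2 (1.2 equiv), THF, −78 °C (in situ quench); pentane, filtration, used crude
Reagents that add atoms: chlorotrimethylsilane, C[Si](C)(C)Cl
Why: Kinetic enolisation with in situ silyl trapping: the acetyl group, twisted out of the plane of the push–pull alkene, offers the most acidic and most accessible α-protons whereas the ring carbonyl is a vinylogous ester, and the enolate is O-silylated as it forms at −78 °C, which leaves no time for proton transfer to the ring positions or for E1cB loss of the silyloxy group.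

**Step 6**
Reactants: 9 3-bromo-4-methoxybenzaldehyde; 10 tributyl(3-methylbut-2-enyl)stannane
Product: 11 4-methoxy-3-(3-methylbut-2-enyl)benzaldehyde
Conditions: Pd(PPh3)4 (5 mol %), DMF, 100 °C
Reagents that add atoms: none
Why: Stille coupling: oxidative addition of the aryl bromide to zerovalent palladium, transfer of the prenyl group from tin and reductive elimination at the less substituted allyl terminus should give the linear prenyl arene, with the aldehyde and the aryl ether as spectators.

**Step 7**
Reactants: 11 4-methoxy-3-(3-methylbut-2-enyl)benzaldehyde; 8 5-(tert-butyldimethylsilyloxy)-3-methoxy-2-[1-(trimethylsilyloxy)vinyl]cyclohex-2-en-1-one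
Product: 14 (2S)-7-(tert-butyldimethylsilyloxy)-2-[4-methoxy-3-(3-methylbut-2-enyl)phenyl]-2,3,7,8-tetrahydro-4H-chromene-4,5(6H)-dione, via silyl aldol ether 12 (not isolated), via hydroxy ketone 13 (not isolated)
Conditions: (S)-BINOL (20 mol %), Ti(OiPr)4 (20 mol %), 4 Å MS, Et2O, −20 °C; then MeOH (3 equiv), PPTS (0.3 equiv), CH2Cl2, 0 °C to rt
Reagents that add atoms: none
Why: The (S)-BINOL–titanium complex binds the aldehyde oxygen of 11 and the terminal CH2 of silyl dienol ether 8 adds to the carbonyl carbon through an open transition state (Mukaiyama aldol addition; the 1-silyloxyvinyl group is twisted out of the plane of the tetrasubstituted ring alkene, so a concerted cycloaddition is not expected), after which silyl transfer to the aldolate gives 12 and frees the catalyst. Methanol and PPTS then take off the trimethylsilyl group to give 13, whose hydroxyl adds to C8a of the vinylogous ester and expels methanol, closing ring C by a 6-endo-trig addition–elimination. The closest known reaction type is the BINOL/Ti(OiPr)4-catalysed aldol–cyclisation (formal hetero-Diels–Alder reaction) of 1-methoxy-3-silyloxybutadienes with aromatic aldehydes to 2-aryl-2,3-dihydro-4H-pyran-4-ones. C2 is set in the C–C bond formation under catalyst control: by analogy with the allylation and aldol reactions of this catalyst the (S)-ligand should direct the nucleophile to the Si face of the aldehyde, which corresponds to 2S, and the carbinol C–O bond is not broken in the ring closure, so the configuration is carried into 14. The step needs O-cyclisation at C8a in preference to dehydration or ionisation of the 4-methoxybenzylic carbinol, and survival of the ring A silyl ether and the prenyl alkene; this is secured by C8a being activated by both the C4 and the C5 carbonyl and carrying a methoxy leaving group, so that an acid no stronger than a pyridinium salt is enough, while the racemic ring A carbinol centre of 8 is remote and merely gives two C7 epimers of 14 that converge in step 9.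

**Step 8**
Reactants: 14 (2S)-7-(tert-butyldimethylsilyloxy)-2-[4-methoxy-3-(3-methylbut-2-enyl)phenyl]-2,3,7,8-tetrahydro-4H-chromene-4,5(6H)-dione
Product: 15 (2S)-7-hydroxy-2-[4-methoxy-3-(3-methylbut-2-enyl)phenyl]-2,3,7,8-tetrahydro-4H-chromene-4,5(6H)-dione
Conditions: HF·pyridine, pyridine, THF, 0 °C to rt
Reagents that add atoms: none
Why: Fluoride-mediated silyl ether cleavage under buffered, weakly acidic conditions should free the alcohol without enolising the β-hydroxy ketone (no E1cB dehydration, no retro-oxa-Michael opening at C2) and without ionising the 4-methoxybenzylic C2–O1 bond or adding to the prenyl alkene.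

**Step 9**
Reactants: 15 (2S)-7-hydroxy-2-[4-methoxy-3-(3-methylbut-2-enyl)phenyl]-2,3,7,8-tetrahydro-4H-chromene-4,5(6H)-dione
Product: 17 4'-O-methyllicoflavanone, via trione 16 (not isolated)
Conditions: Dess–Martin periodinane (1.1 equiv), CH2Cl2, 0 °C; aq. Na2S2O3/pH 7 phosphate work-up
Reagents that add atoms: none
Why: Dess–Martin oxidation of the secondary alcohol converts both C7 epimers into the 4,5,7-trione 16, the keto tautomer of a phloroglucinol, which enolises at once to the aromatic 5,7-dihydroxy ring; the oxidant is non-basic and is known to turn β-hydroxy ketones into 1,3-diketones without dehydration, so C2 is not touched.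

**Compound list**

1 | phloroglucinol | Oc1cc(O)cc(O)c1 | starting material
2 | 5-hydroxycyclohexane-1,3-dione | O=C1CC(O)CC(=O)C1 | intermediate
3 | 3,5-bis(tert-butyldimethylsilyloxy)cyclohex-2-en-1-one (racemic at C5) | CC(C)(C)[Si](C)(C)OC1=CC(=O)CC(O[Si](C)(C)C(C)(C)C)C1 | intermediate
4 | 5-(tert-butyldimethylsilyloxy)cyclohexane-1,3-dione | CC(C)(C)[Si](C)(C)OC1CC(=O)CC(=O)C1 | intermediate
5 | 3-acetoxy-5-(tert-butyldimethylsilyloxy)cyclohex-2-en-1-one (racemic at C5) | CC(=O)OC1=CC(=O)CC(O[Si](C)(C)C(C)(C)C)C1 | intermediate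
6 | 2-acetyl-5-(tert-butyldimethylsilyloxy)-3-hydroxycyclohex-2-en-1-one (enol tautomers interconvert, no fixed stereocentre) | CC(=O)C1=C(O)CC(O[Si](C)(C)C(C)(C)C)CC1=O | intermediate
7 | 2-acetyl-5-(tert-butyldimethylsilyloxy)-3-methoxycyclohex-2-en-1-one (racemic at C5) | CC(=O)C1=C(OC)CC(O[Si](C)(C)C(C)(C)C)CC1=O | intermediate
8 | 5-(tert-butyldimethylsilyloxy)-3-methoxy-2-[1-(trimethylsilyloxy)vinyl]cyclohex-2-en-1-one (racemic at C5) | C=C(O[Si](C)(C)C)C1=C(OC)CC(O[Si](C)(C)C(C)(C)C)CC1=O | intermediate
9 | 3-bromo-4-methoxybenzaldehyde | COc1ccc(C=O)cc1Br | starting material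
10 | tributyl(3-methylbut-2-enyl)stannane | CCCC[Sn](CCCC)(CCCC)CC=C(C)C | starting material
11 | 4-methoxy-3-(3-methylbut-2-enyl)benzaldehyde | COc1ccc(C=O)cc1CC=C(C)C | intermediate
12 | 5-(tert-butyldimethylsilyloxy)-3-methoxy-2-[(3S)-3-[4-methoxy-3-(3-methylbut-2-enyl)phenyl]-3-(trimethylsilyloxy)propanoyl]cyclohex-2-en-1-one (both C5 epimers) | COc1ccc([C@@H](O[Si](C)(C)C)CC(=O)C2=C(OC)CC(O[Si](C)(C)C(C)(C)C)CC2=O)cc1CC=C(C)C | intermediate
13 | 5-(tert-butyldimethylsilyloxy)-2-[(3S)-3-hydroxy-3-[4-methoxy-3-(3-methylbut-2-enyl)phenyl]propanoyl]-3-methoxycyclohex-2-en-1-one (both C5 epimers) | COc1ccc([C@@H](O)CC(=O)C2=C(OC)CC(O[Si](C)(C)C(C)(C)C)CC2=O)cc1CC=C(C)C | intermediate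
14 | (2S)-7-(tert-butyldimethylsilyloxy)-2-[4-methoxy-3-(3-methylbut-2-enyl)phenyl]-2,3,7,8-tetrahydro-4H-chromene-4,5(6H)-dione (both C7 epimers) | COc1ccc([C@@H]2CC(=O)C3=C(CC(O[Si](C)(C)C(C)(C)C)CC3=O)O2)cc1CC=C(C)C | intermediate
15 | (2S)-7-hydroxy-2-[4-methoxy-3-(3-methylbut-2-enyl)phenyl]-2,3,7,8-tetrahydro-4H-chromene-4,5(6H)-dione (both C7 epimers) | COc1ccc([C@@H]2CC(=O)C3=C(CC(O)CC3=O)O2)cc1CC=C(C)C | intermediate
16 | (2S)-2-[4-methoxy-3-(3-methylbut-2-enyl)phenyl]-2,3-dihydro-4H-chromene-4,5,7(6H,8H)-trione | COc1ccc([C@@H]2CC(=O)C3=C(CC(=O)CC3=O)O2)cc1CC=C(C)C | intermediate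
17 | 4'-O-methyllicoflavanone, (2S)-5,7-dihydroxy-2-[4-methoxy-3-(3-methylbut-2-enyl)phenyl]-2,3-dihydro-4H-chromen-4-one | COc1ccc([C@@H]2CC(=O)c3c(O)cc(O)cc3O2)cc1CC=C(C)C | target

**Step count**

Total: 9 steps. Longest linear sequence: 8 steps (steps 1–5 and 7–9, from phloroglucinol).

**Steps most likely to fail**

Step 5. The base may deprotonate the ring (C6, or the doubly vinylogous C4) instead of the acetyl group, and the ring anion may then lose silanolate by E1cB elimination, which aromatises ring A without its C7 oxygen. The fallback carries the ring oxygen through enolisation as a lithium alkoxide, which cannot leave and lowers the acidity of the neighbouring ring CH2 groups.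
- Setting out from 7, HF·pyridine/pyridine (THF, 0 °C) should give 2-acetyl-5-hydroxy-3-methoxycyclohex-2-en-1-one F1.
- LiN(SiMe3)2 (2.2 equiv, THF, −78 °C) followed by TMSCl should give 3-methoxy-5-(trimethylsilyloxy)-2-[1-(trimethylsilyloxy)vinyl]cyclohex-2-en-1-one F2.
- Under the conditions of step 7, F2 and 11 should give the bis(trimethylsilyl) aldol adduct F3.
- Methanol/PPTS removes both silyl groups to give the dihydroxy ketone F4, which closes ring C and rejoins the route at 15; step 8 is then not needed.

Step 7. The hindered, cross-conjugated silyl dienol ether may add slowly to an electron-rich aldehyde, the titanium catalyst may be held by the 1,3-dicarbonyl array of the adduct, and an uncatalysed or silyl-cation-catalysed pathway may leak through; all of these lower conversion and facial selectivity. If only the sense of induction is opposite, the (R)-ligand is used. The fallback replaces Lewis-acid activation by a more nucleophilic amino-siloxy diene and hydrogen-bond catalysis.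
- Setting out from 7, dimethylamine (THF, 0 °C) exchanges the methoxy group to give the vinylogous amide 2-acetyl-5-(tert-butyldimethylsilyloxy)-3-(dimethylamino)cyclohex-2-en-1-one F5.
- KN(SiMe3)2/TBSCl (THF, −78 °C) should give the amino-siloxy diene F6.
- F6 and 11 with 1-naphthyl-TADDOL (20 mol %, the enantiomer that opens the Si face; toluene, −40 °C) should give the aminal adduct F7.
- Acetyl chloride (CH2Cl2, −78 °C) expels the amine and the enol silyl group from F7 and rejoins the route at 14.

Step 9. The electron-rich resorcinol ring may be oxidised further by the hypervalent iodine reagent once it has formed, or the β-hydroxy ketone may dehydrate under the acetic acid released, giving the 7-deoxy phenol. The fallback dehydrogenates the silyl ether instead of oxidising the alcohol (Saegusa–Ito oxidation).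
- Setting out from 14, TMSOTf/Et3N (CH2Cl2, −78 °C) should give the ring A trimethylsilyl dienol ether F8.
- Pd(OAc)2 (1.1 equiv, MeCN, rt; divalent palladium, β-hydride elimination from C7) should give, after tautomerisation, the 7-O-silyl flavanone F9.
- HF·pyridine/pyridine (THF, 0 °C) removes the aryl silyl ether and rejoins the route at 17.

**Further compounds**

F1 | step 5 | 2-acetyl-5-hydroxy-3-methoxycyclohex-2-en-1-one (racemic) | CC(=O)C1=C(OC)CC(O)CC1=O
F2 | step 5 | 3-methoxy-5-(trimethylsilyloxy)-2-[1-(trimethylsilyloxy)vinyl]cyclohex-2-en-1-one (racemic) | C=C(O[Si](C)(C)C)C1=C(OC)CC(O[Si](C)(C)C)CC1=O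
F3 | step 5 | bis(trimethylsilyl) aldol adduct, 3-methoxy-2-[(3S)-3-[4-methoxy-3-(3-methylbut-2-enyl)phenyl]-3-(trimethylsilyloxy)propanoyl]-5-(trimethylsilyloxy)cyclohex-2-en-1-one | COc1ccc([C@@H](O[Si](C)(C)C)CC(=O)C2=C(OC)CC(O[Si](C)(C)C)CC2=O)cc1CC=C(C)C
F4 | step 5 | dihydroxy ketone, 5-hydroxy-2-[(3S)-3-hydroxy-3-[4-methoxy-3-(3-methylbut-2-enyl)phenyl]propanoyl]-3-methoxycyclohex-2-en-1-one | COc1ccc([C@@H](O)CC(=O)C2=C(OC)CC(O)CC2=O)cc1CC=C(C)C
F5 | step 7 | 2-acetyl-5-(tert-butyldimethylsilyloxy)-3-(dimethylamino)cyclohex-2-en-1-one (racemic) | CC(=O)C1=C(N(C)C)CC(O[Si](C)(C)C(C)(C)C)CC1=O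
F6 | step 7 | amino-siloxy diene, 5-(tert-butyldimethylsilyloxy)-2-[1-(tert-butyldimethylsilyloxy)vinyl]-3-(dimethylamino)cyclohex-2-en-1-one (racemic) | C=C(O[Si](C)(C)C(C)(C)C)C1=C(N(C)C)CC(O[Si](C)(C)C(C)(C)C)CC1=O
F7 | step 7 | aminal adduct, (2S)-4,7-bis(tert-butyldimethylsilyloxy)-8a-(dimethylamino)-2-[4-methoxy-3-(3-methylbut-2-enyl)phenyl]-2,3,6,7,8,8a-hexahydro-5H-chromen-5-one | COc1ccc([C@@H]2CC(O[Si](C)(C)C(C)(C)C)=C3C(=O)CC(O[Si](C)(C)C(C)(C)C)CC3(N(C)C)O2)cc1CC=C(C)C
F8 | step 9 | ring A trimethylsilyl dienol ether, (2S)-7-(tert-butyldimethylsilyloxy)-2-[4-methoxy-3-(3-methylbut-2-enyl)phenyl]-5-(trimethylsilyloxy)-2,3,7,8-tetrahydro-4H-chromen-4-one | COc1ccc([C@@H]2CC(=O)C3=C(CC(O[Si](C)(C)C(C)(C)C)C=C3O[Si](C)(C)C)O2)cc1CC=C(C)C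
F9 | step 9 | 7-O-silyl flavanone, (2S)-7-(tert-butyldimethylsilyloxy)-5-hydroxy-2-[4-methoxy-3-(3-methylbut-2-enyl)phenyl]-2,3-dihydro-4H-chromen-4-one | COc1ccc([C@@H]2CC(=O)c3c(O)cc(O[Si](C)(C)C(C)(C)C)cc3O2)cc1CC=C(C)C
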